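**Retrosynthetic overview**
1. Target 10 is two andrographolide-derived ent-labdane halves joined only by the C15–C12' ketone bond. No carbocycle is built: both decalins and their ten stereocentres are bought in andrographolide 1.
2. Last C–C bond: C15–C12', made photochemically by adding the C15 acetal radical of left half 7 to allylic acetate 3 with loss of AcOH (radical SN2'). C12' is set anti to the 14'-acetoxy group.
3. Left half 7 comes from the same acetate 3 by elimination, deconjugative methanolysis of the lactone (C16 to CO2Me, C15 to aldehyde level) and acetal formation.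
4. 3 comes from 1 by 3,19-acetonide formation and 14-O-acetylation. One final acid hydrolysis frees the ketone and the diol.
5. Ring events: left lactone opened (step 3), right butenolide formed (step 4).

Assumption: andrographolide numbering is used for both halves (primes for the butenolide half), and andrographolide is the only chiral purchase.

**Step 1**
Reactants: 1 andrographolide
Product: 2 3,19-O-isopropylideneandrographolide
Conditions: Me2C(OMe)2, PPTS (cat.), toluene–DMSO, 80 °C
Reagents that add atoms: 2,2-dimethoxypropane, COC(C)(C)OC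
Why: Acid-catalysed transacetalisation gives the favoured six-membered acetonide of the C3/C19 1,3-diol and leaves the allylic 14-OH free; no stereocentre is touched.

**Step 2**
Reactants: 2 3,19-O-isopropylideneandrographolide
Product: 3 14-O-acetyl-3,19-O-isopropylideneandrographolide
Conditions: Ac2O, DMAP (cat.), pyridine, CH2Cl2, 0 °C
Reagents that add atoms: acetic anhydride, CC(=O)OC(C)=O
Why: DMAP-catalysed acylation of the only free hydroxyl, run cold so the new allylic acetate does not eliminate; C14 stays S.

**Step 3**
Reactants: 3 14-O-acetyl-3,19-O-isopropylideneandrographolide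
Product: 7 methyl (12E)-3,19-dihydroxy-15,15-dimethoxy-ent-labda-8(17),12-dien-16-oate, via dienyl butenolide 4 (not isolated), via enol lactone 5 (not isolated), via aldehyde ester 6 (not isolated)
Conditions: DBU, THF, 25 °C; then NaOMe, MeOH, 0 → 25 °C; then TsOH·H2O, MeOH, 25 °C
Reagents that add atoms: methanol, CO; sodium methoxide, C[O-].[Na+]
Why: DBU removes AcOH by vinylogous E1cB elimination to give 4; methoxide then forms the 2-oxidofuran of 4, which is reprotonated on the side chain to enol lactone 5 (or its C13-protonated isomer, which converges), and irreversible enol-ester methanolysis gives 6 with the thermodynamic 12E geometry (C11 trans to CO2Me, as in tiglates); acidic methanol finally forms the dimethyl acetal and transacetalises the acetonide (E1cB elimination, dienolate deconjugation, enol-ester methanolysis, acetalisation).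

**Step 4**
Reactants: 7 methyl (12E)-3,19-dihydroxy-15,15-dimethoxy-ent-labda-8(17),12-dien-16-oate (1.0 equiv); 3 14-O-acetyl-3,19-O-isopropylideneandrographolide (1.5 equiv)
Product: 8 the 15,15-dimethyl ketal 3',19'-O-isopropylidene derivative of the target (C15(OMe)2 bonded to C12', 12'S, Δ13',14'-butenolide)
Conditions: (Bu4N)4[W10O32] (5 mol %), MeCN, 390 nm LEDs, 20 °C, Ar
Reagents that add atoms: none
Why: Proposed new method: photoexcited decatungstate abstracts the hydridic acetal C15–H of 7 to give a nucleophilic α,α-dimethoxyalkyl radical (used instead of the aldehyde because the β,γ-unsaturated acyl radical would lose CO to an ester-substituted allyl radical), which adds to C12' of the exocyclic enoate of 3 on the face opposite the 14'-acetoxy group, so the purchased 14'S centre is relayed to 12'S; reduced decatungstate then reduces the α-lactone radical to its enolate, which expels acetate by E1cB to give the butenolide and returns the catalyst, the closest known reactions being decatungstate-photocatalysed Giese additions of acetal radicals to acrylates and radical addition/β-elimination on Morita–Baylis–Hillman acetates, neither shown for a tertiary ketal radical on a β-substituted cyclic acetate with 1,3-chirality transfer.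

**Step 5**
Reactants: 8 the 15,15-dimethyl ketal 3',19'-O-isopropylidene derivative of the target
Product: 10 CNP0330094.1 (target), via ketone acetonide 9 (not isolated)
Conditions: AcOH–H2O (7:3), 25 °C
Reagents that add atoms: water, O
Why: Acid-catalysed hydrolysis cleaves the acyclic dimethyl ketal first (giving 9) and then the 1,3-dioxane acetonide, under conditions too mild to enolise the C15 ketone or move the exocyclic alkenes, so C12' and both alkene positions are kept.

**Compound list**
1 | andrographolide | C=C1CC[C@@H]2[C@](C)(CO)[C@H](O)CC[C@@]2(C)[C@@H]1C/C=C1/C(=O)OC[C@H]1O | starting material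
2 | 3,19-O-isopropylideneandrographolide | C=C1CC[C@@H]2[C@]3(C)COC(C)(C)O[C@@H]3CC[C@@]2(C)[C@@H]1C/C=C1/C(=O)OC[C@H]1O | intermediate
3 | 14-O-acetyl-3,19-O-isopropylideneandrographolide | C=C1CC[C@@H]2[C@]3(C)COC(C)(C)O[C@@H]3CC[C@@]2(C)[C@@H]1C/C=C1/C(=O)OC[C@H]1OC(C)=O | intermediate
4 | 3,19-O-isopropylidene-14-deoxy-11,12-didehydroandrographolide ((11E)-dienyl butenolide) | C=C1CC[C@@H]2[C@]3(C)COC(C)(C)O[C@@H]3CC[C@@]2(C)[C@@H]1/C=C/C1=CCOC1=O | intermediate (not isolated)
5 | 3,19-O-isopropylidene-14-deoxy-14,15-didehydroandrographolide ((12E)-3-alkylidene-furan-2(3H)-one enol lactone) | C=C1CC[C@@H]2[C@]3(C)COC(C)(C)O[C@@H]3CC[C@@]2(C)[C@@H]1C/C=C1/C(=O)OC=C1 | intermediate (not isolated)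
6 | methyl (12E)-3,19-O-isopropylidene-15-oxo-ent-labda-8(17),12-dien-16-oate (aldehyde ester) | C=C1CC[C@@H]2[C@]3(C)COC(C)(C)O[C@@H]3CC[C@@]2(C)[C@@H]1C/C=C(\CC=O)C(=O)OC | intermediate (not isolated)
7 | methyl (12E)-3,19-dihydroxy-15,15-dimethoxy-ent-labda-8(17),12-dien-16-oate (left half; side chain CH2–CH=C(CO2Me)–CH2–CH(OMe)2) | C=C1CC[C@@H]2[C@](C)(CO)[C@H](O)CC[C@@]2(C)[C@@H]1C/C=C(\CC(OC)OC)C(=O)OC | intermediate
8 | 15,15-dimethyl ketal 3',19'-O-isopropylidene derivative of the target (12'S) | C=C1CC[C@@H]2[C@](C)(CO)[C@H](O)CC[C@@]2(C)[C@@H]1C/C=C(\CC(OC)(OC)[C@@H](C[C@@H]1C(=C)CC[C@@H]2[C@]3(C)COC(C)(C)O[C@@H]3CC[C@]21C)C1=CCOC1=O)C(=O)OC | intermediate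
9 | 3',19'-O-isopropylidene derivative of the target (C15 ketone, 12'S) | C=C1CC[C@@H]2[C@](C)(CO)[C@H](O)CC[C@@]2(C)[C@@H]1C/C=C(\CC(=O)[C@@H](C[C@@H]1C(=C)CC[C@@H]2[C@]3(C)COC(C)(C)O[C@@H]3CC[C@]21C)C1=CCOC1=O)C(=O)OC | intermediate (not isolated)
10 | CNP0330094.1 | C=C1CC[C@@H]2[C@](C)(CO)[C@H](O)CC[C@@]2(C)[C@@H]1C/C=C(\CC(=O)[C@@H](C[C@@H]1C(=C)CC[C@@H]2[C@](C)(CO)[C@H](O)CC[C@]21C)C1=CCOC1=O)C(=O)OC | target

**Step count**
Total steps: 5. Longest linear sequence: 5 (1 → 2 → 3 → 7 → 8 → 10; 3 is used a second time as the coupling partner in step 4).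

**Steps most likely to fail**

Step 3 is the least secure of the conventional steps. The 2-oxidofuran of 4 may simply return 4, and the freed aldehyde may move its alkene into conjugation (C13=C14) or undergo aldol reaction before it is trapped as the acetal. The fallback builds the side chain instead of isomerising it; it sets out from 2 and comes back at 7. Exhaustive ozonolysis of 2 (O3, CH2Cl2–MeOH, −78 °C; Me2S) cleaves both alkenes and gives the keto aldehyde F1. Horner–Wadsworth–Emmons olefination of the aldehyde only, with methyl 2-(dimethoxyphosphoryl)-4,4-dimethoxybutanoate (NaH, THF, 0 °C), gives the (12E)-keto enoate acetal F2. Wittig methylenation of the C8 ketone (Ph3P=CH2 from Ph3PCH3Br and KN(SiMe3)2, THF) restores the exocyclic methylene and gives the acetonide acetal F3. PPTS in MeOH then transacetalises the acetonide without touching the dimethyl acetal and delivers 7.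

Step 4, the proposed new reaction, can fail in three ways: hydrogen abstraction at carbinol or allylic C–H bonds instead of C15–H, slow addition of the tertiary ketal radical to the trisubstituted acceptor, or wrong facial selectivity at C12'. The fallback uses polar acyl-anion chemistry of a known type; it sets out from 7 and comes back at 9. Mild hydrolysis of 7 (PPTS, acetone–H2O, 25 °C) gives the aldehyde ester F4. A thiazolium-catalysed Stetter reaction of F4 with 3 (3-benzyl-5-(2-hydroxyethyl)-4-methylthiazolium chloride, Et3N, EtOH, 70 °C) adds the Breslow intermediate to C12'; the resulting enolate expels acetate and gives 9, which is deprotected to 10 under the step 5 conditions.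

Step 5 may epimerise C12' (α to the new ketone and allylic to the butenolide) or isomerise the C12=C13 and exocyclic alkenes during the longer acid exposure needed for the acetonide. The fallback removes the acetonide before the coupling, so the last step is only a ketal cleavage; it sets out from 3 and comes back at 10. Treating 3 with AcOH–H2O (7:3, 25 °C) gives 14-O-acetylandrographolide F5. Coupling F5 with 7 under the step 4 conditions gives the tetraol dimethyl ketal F6. F6 is unmasked under nearly neutral conditions (oxalic acid on wet silica gel, CH2Cl2, 25 °C) to give 10.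

**Further compounds**
F1 | step 3 | 3,19-O-isopropylidene-8-oxo-13,14,15,16,17-pentanor-ent-labdan-12-al (keto aldehyde) | O=C1CC[C@@H]2[C@]3(C)COC(C)(C)O[C@@H]3CC[C@@]2(C)[C@@H]1CC=O
F2 | step 3 | methyl (12E)-3,19-O-isopropylidene-15,15-dimethoxy-8-oxo-17-nor-ent-labd-12-en-16-oate (keto enoate acetal) | O=C1CC[C@@H]2[C@]3(C)COC(C)(C)O[C@@H]3CC[C@@]2(C)[C@@H]1C/C=C(\CC(OC)OC)C(=O)OC
F3 | step 3 | methyl (12E)-3,19-O-isopropylidene-15,15-dimethoxy-ent-labda-8(17),12-dien-16-oate (acetonide acetal) | C=C1CC[C@@H]2[C@]3(C)COC(C)(C)O[C@@H]3CC[C@@]2(C)[C@@H]1C/C=C(\CC(OC)OC)C(=O)OC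
F4 | step 4 | methyl (12E)-3,19-dihydroxy-15-oxo-ent-labda-8(17),12-dien-16-oate (aldehyde ester) | C=C1CC[C@@H]2[C@](C)(CO)[C@H](O)CC[C@@]2(C)[C@@H]1C/C=C(\CC=O)C(=O)OC
F5 | step 5 | 14-O-acetylandrographolide | C=C1CC[C@@H]2[C@](C)(CO)[C@H](O)CC[C@@]2(C)[C@@H]1C/C=C1/C(=O)OC[C@H]1OC(C)=O
F6 | step 5 | 15,15-dimethyl ketal of the target (free tetraol, 12'S) | C=C1CC[C@@H]2[C@](C)(CO)[C@H](O)CC[C@@]2(C)[C@@H]1C/C=C(\CC(OC)(OC)[C@@H](C[C@@H]1C(=C)CC[C@@H]2[C@](C)(CO)[C@H](O)CC[C@]21C)C1=CCOC1=O)C(=O)OC
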